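**Retrosynthetic overview**
1. 7 ⇒ 6: the C2–Br bond is traced back to the lactam C=O of 4,6-dibromo-3-(methylsulfanyl)oxindole (deoxybromination with aromatisation).
2. 6 ⇒ 5 (key C3–C3a bond): the amide alpha-carbon serves as an enolonium equivalent, an acyl-substituted thionium ion. This joins two carbons that are both donors by nature, the enolate carbon and the anilide ortho carbon.
3. 5 ⇒ 4 ⇒ 3: the cation is unmasked from the same sulfide that the target keeps as its SMe group (S-bromination, halo-Pummerer shift, bromide abstraction).
4. 3 ⇒ 1 + 2: amide bond. The mirror symmetry of 3,5-dibromoaniline makes both ortho carbons identical, so only the 4,6-dibromo pattern can form.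
5. Ring order: the benzene ring is bought. The pyrrole ring is the only ring made, and it is closed in the last flask.

Assumption: the target is planar and has no stereocentre or stereoaxis, so it is one achiral compound and no enantiomer has to be selected.

**Step 1**
Reactants: 1 3,5-dibromoaniline; 2 (methylsulfanyl)acetyl chloride
Product: 3 N-(3,5-dibromophenyl)-2-(methylsulfanyl)acetamide
Conditions: K2CO3 (1.5 equiv), THF, 0 °C to rt, 2 h
Reagents that add atoms: none
Why: Schotten–Baumann-type N-acylation, in which the acyl chloride is reactive enough for the weakly basic dibromoaniline, K2CO3 takes up the HCl, the aryl bromides and the sulfide are untouched, and no stereocentre is formed.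

**Step 2**
Reactants: 3 N-(3,5-dibromophenyl)-2-(methylsulfanyl)acetamide
Product: 7 2,4,6-tribromo-3-(methylsulfanyl)-1H-indole, via alpha-bromo sulfide 4 (not isolated), via acyl thionium bromide 5 (not isolated), via 3-(methylsulfanyl)oxindole 6 (not isolated)
Conditions: NBS (1.0 equiv), CH2Br2, 0 °C, 30 min; SnBr4 (1.5 equiv), 0 to 60 °C, 3 h; POBr3 (2.5 equiv), 85 °C, 8 h; cold aq NaHCO3
Reagents that add atoms: phosphoryl bromide (POBr3), O=P(Br)(Br)Br
Why: Proposed new method: NBS brominates sulfur and a halo-Pummerer shift gives 4, SnBr4 abstracts bromide to leave the acyl thionium ion 5, whose amide alpha-carbon (by nature an enolate donor) now acts as an enolonium-type acceptor and is attacked by the anilide ortho carbon (also a donor by nature, and a position to which N, 3-Br and 5-Br all direct) in an intramolecular Friedel–Crafts closure to 6, whose easily enolised lactam is O-phosphorylated by POBr3 and displaced by bromide with aromatisation to 7, so that the transient C3 stereocentre of 4 and 6 ends trigonal; the closest known reaction types are the Pummerer/alpha-halo-sulfide variant of the Stollé oxindole synthesis and the POBr3 deoxybromination of oxindoles to 2-bromoindoles, run here in one flask where reagents and solvent contain bromide as the only halide (so no 2-chloroindole can form), on an NH anilide with a doubly brominated ring.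

**Compound list**
1 | 3,5-dibromoaniline | Nc1cc(Br)cc(Br)c1 | starting material
2 | (methylsulfanyl)acetyl chloride | CSCC(=O)Cl | starting material
3 | N-(3,5-dibromophenyl)-2-(methylsulfanyl)acetamide | CSCC(=O)Nc1cc(Br)cc(Br)c1 | intermediate
4 | 2-bromo-N-(3,5-dibromophenyl)-2-(methylsulfanyl)acetamide (racemic) | CSC(Br)C(=O)Nc1cc(Br)cc(Br)c1 | intermediate
5 | [2-(3,5-dibromoanilino)-2-oxoethylidene](methyl)sulfonium bromide (acyl thionium ion pair, bromide held by SnBr4) | C[S+]=CC(=O)Nc1cc(Br)cc(Br)c1.[Br-] | intermediate
6 | 4,6-dibromo-3-(methylsulfanyl)-1,3-dihydro-2H-indol-2-one (racemic, C3 labile) | CSC1C(=O)Nc2cc(Br)cc(Br)c12 | intermediate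
7 | 2,4,6-tribromo-3-(methylsulfanyl)-1H-indole (achiral) | CSc1c(Br)[nH]c2cc(Br)cc(Br)c12 | target

**Total step count:** 2
**Longest linear sequence:** 2 (1 → 3 → 7)

**Steps most likely to fail**
The route has only two steps. The two independent stages of step 2 are therefore ranked separately, followed by step 1.

1. Step 2, ring-closure stage (5 → 6).
   - Risk: the ring carries two bromines and the attacked carbon sits next to one of them. The NH anilide also prefers the rotamer that turns the ring away from the cation.
   - Fallback (sets out from 1, comes back at 6): the polarity roles are exchanged in a Gassman oxindole synthesis, so the ring becomes the acceptor and the alpha-carbon the donor. tBuOCl in CH2Cl2 at −65 °C turns 1 into N-chloro-3,5-dibromoaniline F1. Ethyl (methylsulfanyl)acetate attacks it through sulfur to give the azasulfonium chloride F2. Et3N deprotonates this to the ester-stabilised sulfonium ylide F3. The ylide shifts [2,3]-sigmatropically onto the ortho carbon and rearomatises to ethyl 2-(2-amino-4,6-dibromophenyl)-2-(methylsulfanyl)acetate F4. Stirring with 2 M HCl closes the lactam to 6, which is isolated and treated with POBr3 alone, as in the last stage of step 2.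

2. Step 2, deoxybromination stage (6 → 7).
   - Risk: hot POBr3 and HBr may cleave the C3–S bond or degrade the 2-bromoindole.
   - Fallback (sets out from 6, comes back at 7): the C2 bromine is introduced by electrophilic substitution instead of from the lactam oxygen. Compound 6 is isolated after the SnBr4 stage and reduced with iBu2AlH (3 equiv, THF, 0 °C) to 4,6-dibromo-3-(methylsulfanyl)indolin-2-ol F5. This loses water on mildly acidic work-up to give 4,6-dibromo-3-(methylsulfanyl)-1H-indole F6. NBS (1.0 equiv, THF, −78 to 0 °C) then brominates C2, the only free pyrrole carbon, to give 7.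

3. Step 1.
   - Risk: low. The acyl chloride 2 ages through its own sulfur, and the aniline is a weak nucleophile.
   - Fallback (sets out from 1, comes back at 3): the C–S bond is made after the amide bond. Chloroacetyl chloride with K2CO3 in THF at 0 °C gives 2-chloro-N-(3,5-dibromophenyl)acetamide F7. NaSMe in THF/EtOH at rt displaces the chloride to give 3.

**Further compounds**
F1 | step 2 | N-chloro-3,5-dibromoaniline | ClNc1cc(Br)cc(Br)c1
F2 | step 2 | (3,5-dibromoanilino)(2-ethoxy-2-oxoethyl)(methyl)sulfonium chloride (racemic at sulfur) | CCOC(=O)C[S+](C)Nc1cc(Br)cc(Br)c1.[Cl-]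
F3 | step 2 | (3,5-dibromoanilino)(methyl)sulfonium (ethoxycarbonyl)methylide | CCOC(=O)[CH-][S+](C)Nc1cc(Br)cc(Br)c1
F4 | step 2 | ethyl 2-(2-amino-4,6-dibromophenyl)-2-(methylsulfanyl)acetate (racemic) | CCOC(=O)C(SC)c1c(N)cc(Br)cc1Br
F5 | step 2 | 4,6-dibromo-3-(methylsulfanyl)indolin-2-ol (racemic, mixture of diastereomers) | CSC1C(O)Nc2cc(Br)cc(Br)c12
F6 | step 2 | 4,6-dibromo-3-(methylsulfanyl)-1H-indole | CSc1c[nH]c2cc(Br)cc(Br)c12
F7 | step 1 | 2-chloro-N-(3,5-dibromophenyl)acetamide | ClCC(=O)Nc1cc(Br)cc(Br)c1
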